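Each half is a cyclohexane (ring A, C1–C6) fused at C5–C6 to a seven-membered lactone (ring B: C5, C6, C7=C8, C9, O10, C11); C12 is the carboxyl carbon on C8 and C13 the CH2O on C4. The dimer is cut at the C12–O ester between the mirror-image halves. Because C12 sits on the ring-B alkene carbon C8 in both halves, it is brought in as carbon monoxide: one palladium-catalysed carbonylation joins the C8 iodide of one antipode, CO and the primary C13 hydroxyl of the other, forming C8–C12 and C12–O together. The precursors are the acetonide-protected iodolactone and the enantiomeric diol carrying a 4-methoxybenzyl ester.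

Key step: step 29

Remarks on the chemistry
- The locants C1–C13 defined above are used for all intermediates. Series A gives the acyl half (from (R)-cryptone); series B is its mirror image and gives the alcohol half. PMB = 4-methoxybenzyl, TIPS = triisopropylsilyl.
- Assumption: the lithium amide of (R,R)-bis(1-phenylethyl)amine is taken to give the (S)-enol ether 6, by analogy with 4-tert-butylcyclohexanone. The sense should be confirmed by the optical rotation of the derived cryptone; if it is reversed, the two amide antipodes are exchanged between the series.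
- The alkynylzinc reagent 4 is made once (step 2) as a stock solution and divided between the two series (steps 5 and 17).
- The C12 acid of the alcohol half is carried as a PMB ester. It is inert to zerovalent palladium in both carbonylations and falls with the acetonide under acid, so no palladium/amine deallylation is run on the allylic lactones.
- The desymmetrisation need not be perfect: in step 29 the minor antipodes should end up mainly in a homochiral diastereomer that chromatography removes.

**Alkyne building block**

Step 1
Reactants: 1 propargyl alcohol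
Product: 2 PMB propargyl ether
Conditions: NaH, 4-MeOC6H4CH2Cl, Bu4NI (cat.), THF/DMF, 0 °C → rt
Reagents that add atoms: 4-methoxybenzyl chloride, COc1ccc(CCl)cc1
Why: Williamson ether synthesis, the sodium alkoxide displacing the benzylic chloride by SN2; no stereocentre is involved.

Step 2
Reactants: 2 PMB propargyl ether
Product: 4 [3-(4-methoxybenzyloxy)prop-1-yn-1-yl]zinc bromide (kept as a THF stock solution under argon for steps 5 and 17), via lithium acetylide 3 (not isolated)
Conditions: n-BuLi, THF, −78 °C; ZnBr2, −78 → 0 °C
Reagents that add atoms: zinc bromide, Br[Zn]Br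
Why: Deprotonation of the terminal alkyne by n-BuLi followed by transmetalation (salt metathesis) of the lithium acetylide with ZnBr2 gives the alkynylzinc bromide, a reagent class that is stable in THF solution; no stereocentre is involved.

**Series A (acyl half)**

Step 3
Reactants: 5 4-isopropylcyclohexanone
Product: 6 (S)-trimethylsilyl enol ether of 5
Conditions: (R,R)-[PhCH(Me)]2NH, n-BuLi, LiCl, THF, −78 °C; Me3SiCl, then 5, −78 °C (in situ quench)
Reagents that add atoms: chlorotrimethylsilane, C[Si](C)(C)Cl
Why: Enantioselective deprotonation (desymmetrisation) of the prochiral ketone: the C2-symmetric chiral lithium amide chooses between the enantiotopic α-methylene groups and the enolate is silylated at once, which makes the isopropyl-bearing carbon (future C1) a stereocentre under reagent control.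

Step 4
Reactants: 6 (S)-trimethylsilyl enol ether
Product: 7 (R)-cryptone
Conditions: Pd(OAc)2 (10 mol %), O2 (1 atm), DMSO, rt
Reagents that add atoms: none
Why: Saegusa–Ito oxidation, in which the palladium enolate undergoes β-hydride elimination to the enone under neutral conditions, so the γ-stereocentre is not touched.

Step 5
Reactants: 7 (R)-cryptone; 4 [3-(4-methoxybenzyloxy)prop-1-yn-1-yl]zinc bromide
Product: 8 series-A silyl enol ether (C4–OSiMe3; C4=C5; PMB-oxypropynyl on C6 trans to the C1 isopropyl)
Conditions: 4 (THF solution), Me3SiOTf, Et2O/THF, −40 °C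
Reagents that add atoms: trimethylsilyl trifluoromethanesulfonate, C[Si](C)(C)OS(=O)(=O)C(F)(F)F
Why: Silyl triflate-promoted conjugate alkynylation of a cyclic enone by an alkynylzinc halide: the alkynyl group should add to C6 anti to the neighbouring isopropyl group (1,6-trans), and the enolate is kept regiodefined as the C4=C5 silyl enol ether.

Step 6
Reactants: 8 series-A silyl enol ether
Product: 10 series-A ketone (C5–CH2OTIPS; substituents on C1, C6 and C5 all trans), via lithium enolate 9 (not isolated)
Conditions: MeLi, THF, 0 °C; iPr3SiOCH2Cl, −78 → −20 °C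
Reagents that add atoms: (triisopropylsiloxy)methyl chloride, ClCO[Si](C(C)C)(C(C)C)C(C)C
Why: Regiospecific enolate alkylation: MeLi cleaves the silyl enol ether to the C4=C5 lithium enolate, which is C-alkylated by the chloromethyl ether (the reaction type of benzyl chloromethyl ether) anti to the C6 alkynyl group, giving the 5,6-trans, all-equatorial and thermodynamically preferred isomer.

Step 7
Reactants: 10 series-A ketone
Product: 11 series-A spiro-epoxide (C13 axial and cis to C11; epoxide oxygen equatorial)
Conditions: Me3S+ I−, KN(SiMe3)2, THF, −10 → 0 °C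
Reagents that add atoms: trimethylsulfonium iodide, C[S+](C)C.[I-]
Why: Corey–Chaykovsky epoxidation: the unstabilised dimethylsulfonium methylide adds irreversibly along the axial direction of the chair ketone, so C13 becomes axial and the C4–O bond equatorial, before the betaine closes to the epoxide.

Step 8
Reactants: 11 series-A spiro-epoxide
Product: 12 series-A diol (tertiary C4–OH equatorial; C13H2OH axial)
Conditions: KOH (2 M aq.), DMSO, 80 °C
Reagents that add atoms: water, O
Why: Base-mediated epoxide hydrolysis in which hydroxide opens the epoxide by SN2 at the unsubstituted C13, so the C4–O bond and the C4 configuration are retained; the hindered TIPS ether, the PMB ether and the propargylic ether should tolerate the water-levelled base.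

Step 9
Reactants: 12 series-A diol
Product: 13 series-A acetonide
Conditions: Me2C(OMe)2, PPTS (cat.), acetone, rt
Reagents that add atoms: 2,2-dimethoxypropane, COC(C)(C)OC
Why: Acid-catalysed transacetalisation (acetonide formation) of the 1,2-diol to the five-membered dioxolane under conditions that leave the silyl and PMB ethers alone.

Step 10
Reactants: 13 series-A acetonide
Product: 15 series-A alkenyl iodide (C7H=C8(I)–C9; C9 cis to C6), via alkenylstannane 14 (not isolated)
Conditions: Bu3SnH, PdCl2(PPh3)2 (3 mol %), THF, 0 °C → rt; then I2, 0 °C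
Reagents that add atoms: iodine, II
Why: Palladium-catalysed syn-hydrostannation of the propargylic ether should place tin on C8 (next to the ether-bearing C9, away from the branched C6) and hydrogen on C7, which sets C9 cis to C6; iododestannylation then exchanges tin for iodine with retention of alkene geometry.

Step 11
Reactants: 15 series-A alkenyl iodide
Product: 16 series-A primary alcohol (C11–OH)
Conditions: Bu4NF, THF, rt
Reagents that add atoms: none
Why: Fluoride-mediated desilylation of the TIPS ether; the PMB ether, acetonide and alkenyl iodide are inert to fluoride.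

Step 12
Reactants: 16 series-A primary alcohol
Product: 17 series-A C11 carboxylic acid
Conditions: TEMPO (20 mol %), PhI(OAc)2, MeCN/pH 7 phosphate buffer, rt
Reagents that add atoms: water, O
Why: Oxoammonium (TEMPO/PhI(OAc)2) oxidation of the primary alcohol through the aldehyde hydrate to the acid at near-neutral pH; C5 already holds its more stable equatorial configuration, so the aldehyde stage should not erode it.

Step 13
Reactants: 17 series-A C11 carboxylic acid
Product: 18 series-A hydroxy acid (C9–OH free)
Conditions: DDQ, CH2Cl2/pH 7 buffer, 0 °C → rt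
Reagents that add atoms: none
Why: Oxidative cleavage of the PMB ether by DDQ (benzylic hydride abstraction, hydrolysis of the oxocarbenium ion), which spares the alkenyl iodide, acetonide and acid.

Step 14
Reactants: 18 series-A hydroxy acid
Product: 19 series-A iodo-oxepinone acetonide (rings A and B trans-fused)
Conditions: 2-methyl-6-nitrobenzoic anhydride, DMAP, Et3N, CH2Cl2 (high dilution, slow addition), rt
Reagents that add atoms: none
Why: Shiina lactonisation (mixed anhydride, DMAP acyl transfer) closes ring B between C11 and the C9 oxygen; the cis C7=C8 alkene and the trans-diequatorial C5/C6 substituents hold the two ends close, and no stereocentre is formed.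

**Series B (alcohol half, mirror-image series)**

Step 15
Reactants: 5 4-isopropylcyclohexanone
Product: 20 (R)-trimethylsilyl enol ether of 5
Conditions: (S,S)-[PhCH(Me)]2NH, n-BuLi, LiCl, THF, −78 °C; Me3SiCl, then 5, −78 °C (in situ quench)
Reagents that add atoms: chlorotrimethylsilane, C[Si](C)(C)Cl
Why: Enantioselective deprotonation as in step 3 with the antipodal lithium amide, which should select the other enantiotopic α-methylene group and so set the opposite configuration at the isopropyl-bearing carbon.

Step 16
Reactants: 20 (R)-trimethylsilyl enol ether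
Product: 21 (S)-cryptone
Conditions: Pd(OAc)2 (10 mol %), O2 (1 atm), DMSO, rt
Reagents that add atoms: none
Why: Saegusa–Ito oxidation as in step 4; the stereocentre is remote from the reacting carbons and is kept.

Step 17
Reactants: 21 (S)-cryptone; 4 [3-(4-methoxybenzyloxy)prop-1-yn-1-yl]zinc bromide
Product: 22 series-B silyl enol ether (enantiomer of 8)
Conditions: 4 (THF solution), Me3SiOTf, Et2O/THF, −40 °C
Reagents that add atoms: trimethylsilyl trifluoromethanesulfonate, C[Si](C)(C)OS(=O)(=O)C(F)(F)F
Why: Silyl triflate-promoted conjugate alkynylation as in step 5, the alkynyl group adding to C6 anti to the isopropyl group on C1.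

Step 18
Reactants: 22 series-B silyl enol ether
Product: 24 series-B ketone (enantiomer of 10), via lithium enolate 23 (not isolated)
Conditions: MeLi, THF, 0 °C; iPr3SiOCH2Cl, −78 → −20 °C
Reagents that add atoms: (triisopropylsiloxy)methyl chloride, ClCO[Si](C(C)C)(C(C)C)C(C)C
Why: Regiospecific enolate alkylation as in step 6, the chloromethyl ether entering at C5 anti to the C6 alkynyl group.

Step 19
Reactants: 24 series-B ketone
Product: 25 series-B spiro-epoxide (enantiomer of 11)
Conditions: Me3S+ I−, KN(SiMe3)2, THF, −10 → 0 °C
Reagents that add atoms: trimethylsulfonium iodide, C[S+](C)C.[I-]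
Why: Corey–Chaykovsky epoxidation as in step 7, axial addition of the sulfonium ylide placing C13 axial and cis to C11.

Step 20
Reactants: 25 series-B spiro-epoxide
Product: 26 series-B diol (enantiomer of 12)
Conditions: KOH (2 M aq.), DMSO, 80 °C
Reagents that add atoms: water, O
Why: Base-mediated epoxide hydrolysis by SN2 attack of hydroxide at C13, as in step 8, with retention at C4.

Step 21
Reactants: 26 series-B diol
Product: 27 series-B acetonide (enantiomer of 13)
Conditions: Me2C(OMe)2, PPTS (cat.), acetone, rt
Reagents that add atoms: 2,2-dimethoxypropane, COC(C)(C)OC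
Why: Acid-catalysed acetonide formation as in step 9.

Step 22
Reactants: 27 series-B acetonide
Product: 29 series-B alkenyl iodide (enantiomer of 15), via alkenylstannane 28 (not isolated)
Conditions: Bu3SnH, PdCl2(PPh3)2 (3 mol %), THF, 0 °C → rt; then I2, 0 °C
Reagents that add atoms: iodine, II
Why: Palladium-catalysed syn-hydrostannation and iododestannylation as in step 10, giving the C8 iodide with C9 cis to C6.

Step 23
Reactants: 29 series-B alkenyl iodide
Product: 30 series-B primary alcohol (enantiomer of 16)
Conditions: Bu4NF, THF, rt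
Reagents that add atoms: none
Why: Fluoride-mediated desilylation as in step 11.

Step 24
Reactants: 30 series-B primary alcohol
Product: 31 series-B C11 carboxylic acid (enantiomer of 17)
Conditions: TEMPO (20 mol %), PhI(OAc)2, MeCN/pH 7 phosphate buffer, rt
Reagents that add atoms: water, O
Why: Oxoammonium oxidation of the primary alcohol to the acid as in step 12.

Step 25
Reactants: 31 series-B C11 carboxylic acid
Product: 32 series-B hydroxy acid (enantiomer of 18)
Conditions: DDQ, CH2Cl2/pH 7 buffer, 0 °C → rt
Reagents that add atoms: none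
Why: Oxidative PMB ether cleavage by DDQ as in step 13.

Step 26
Reactants: 32 series-B hydroxy acid
Product: 33 series-B iodo-oxepinone acetonide (enantiomer of 19)
Conditions: 2-methyl-6-nitrobenzoic anhydride, DMAP, Et3N, CH2Cl2 (high dilution, slow addition), rt
Reagents that add atoms: none
Why: Shiina lactonisation closing ring B as in step 14.

Step 27
Reactants: 33 series-B iodo-oxepinone acetonide; 34 carbon monoxide
Product: 35 series-B PMB ester acetonide (C12 as PMB ester on C8)
Conditions: CO (1 atm), 4-MeOC6H4CH2OH (5 equiv), Pd(OAc)2 (5 mol %), Xantphos (6 mol %), Et3N, toluene, 60 °C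
Reagents that add atoms: 4-methoxybenzyl alcohol, COc1ccc(CO)cc1
Why: Palladium-catalysed alkoxycarbonylation of an alkenyl iodide (oxidative addition, CO insertion, alcoholysis by the excess benzylic alcohol), which forms C8–C12 without touching a stereocentre.

Step 28
Reactants: 35 series-B PMB ester acetonide
Product: 36 series-B diol PMB ester (C4–OH and C13–OH free)
Conditions: AcOH/H2O/THF (3:1:1), 45 °C
Reagents that add atoms: none
Why: Mild acid hydrolysis of the acetonide, under which the PMB ester, the conjugated ester and the lactone should be stable.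

**Union and deprotection**

Step 29
Reactants: 19 series-A iodo-oxepinone acetonide; 34 carbon monoxide; 36 series-B diol PMB ester
Product: 37 protected dimer (acetonide on the acyl half, PMB ester on the alcohol half)
Conditions: CO (1 atm), Pd(OAc)2 (10 mol %), Xantphos (12 mol %), Et3N, DMAP (20 mol %), 4 Å MS, toluene/THF, 50 °C
Reagents that add atoms: none
Why: Pd(OAc)2 is reduced in situ to zerovalent palladium, which adds oxidatively into the C8–I bond of 19; CO inserts to give the C12 acylpalladium (new C8–C12 bond), and the primary C13 hydroxyl of 36, assisted by Et3N and DMAP, displaces palladium to form the C12–O bond. The closest known reaction type is the palladium-catalysed alkoxycarbonylation of alkenyl iodides with a valuable alcohol as the limiting nucleophile. No ring closes and no stereocentre is formed: the alkene geometry is locked in ring B, and the heterochiral pairing is fixed by combining 19 of series A with 36 of series B. The step needs acylation of the primary C13–OH in preference to the tertiary C4–OH, which the steric shielding of the fully substituted carbinol should secure, and it needs capture of the acylpalladium to outrun any palladium-mediated ionisation of the allylic C9–O10 lactone bonds, which CO saturation, the non-polar solvent and the absence of soft nucleophiles should favour. The acetonide keeps the diol of 19 from competing, and the PMB ester of 36, unlike an allyl ester, is inert to zerovalent palladium.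

Step 30
Reactants: 37 protected dimer
Product: 38 CNP0340505.1 (target)
Conditions: CF3CO2H/CH2Cl2/H2O (10:10:1), anisole, 0 °C → rt
Reagents that add atoms: none
Why: Global acidolysis: trifluoroacetic acid cleaves the PMB ester through the 4-methoxybenzyl cation (trapped by anisole in a Friedel–Crafts alkylation) and hydrolyses the acetonide, while the lactones, the linking ester and all stereocentres should be unaffected.

**Compound list**

1 | propargyl alcohol (prop-2-yn-1-ol) | C#CCO | starting material
2 | PMB propargyl ether, 1-methoxy-4-[(prop-2-yn-1-yloxy)methyl]benzene | C#CCOCc1ccc(OC)cc1 | intermediate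
3 | lithium 3-(4-methoxybenzyloxy)prop-1-yn-1-ide | [Li]C#CCOCc1ccc(OC)cc1 | intermediate
4 | [3-(4-methoxybenzyloxy)prop-1-yn-1-yl]zinc bromide (THF stock solution) | Br[Zn]C#CCOCc1ccc(OC)cc1 | intermediate
5 | 4-isopropylcyclohexanone | CC(C)C1CCC(=O)CC1 | starting material
6 | (S)-trimethyl{[4-(propan-2-yl)cyclohex-1-en-1-yl]oxy}silane | CC(C)[C@H]1CCC(O[Si](C)(C)C)=CC1 | intermediate
7 | (R)-cryptone, (R)-4-(propan-2-yl)cyclohex-2-en-1-one | CC(C)[C@H]1CCC(=O)C=C1 | intermediate
8 | series-A silyl enol ether: 1-(trimethylsilyloxy)cyclohex-1-ene carrying 3-[3-(PMB-oxy)prop-1-ynyl] and 4-isopropyl, 3,4-trans (half locants: C4–OSiMe3, C4=C5, alkynyl on C6, isopropyl on C1) | CC(C)[C@H]1CCC(O[Si](C)(C)C)=C[C@@H]1C#CCOCc1ccc(OC)cc1 | intermediate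
9 | series-A lithium enolate (lithium in place of SiMe3 in 8) | CC(C)[C@H]1CCC(O[Li])=C[C@@H]1C#CCOCc1ccc(OC)cc1 | intermediate
10 | series-A ketone: 4-isopropyl-3-[3-(PMB-oxy)prop-1-ynyl]-2-[(TIPS-oxy)methyl]cyclohexan-1-one, 2,3-trans and 3,4-trans (all equatorial) | CC(C)[C@H]1CCC(=O)[C@@H](CO[Si](C(C)C)(C(C)C)C(C)C)[C@@H]1C#CCOCc1ccc(OC)cc1 | intermediate
11 | series-A spiro-epoxide (1-oxaspiro[2.5]octane): epoxide CH2 (C13) axial and cis to C11, epoxide O equatorial | CC(C)[C@H]1CC[C@@]2(CO2)[C@@H](CO[Si](C(C)C)(C(C)C)C(C)C)[C@@H]1C#CCOCc1ccc(OC)cc1 | intermediate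
12 | series-A diol: tertiary C4–OH (equatorial) and C13H2OH (axial, cis to C11) | CC(C)[C@H]1CC[C@@](O)(CO)[C@@H](CO[Si](C(C)C)(C(C)C)C(C)C)[C@@H]1C#CCOCc1ccc(OC)cc1 | intermediate
13 | series-A acetonide (2,2-dimethyl-1,3-dioxolane spiro at C4) | CC(C)[C@H]1CC[C@@]2(COC(C)(C)O2)[C@@H](CO[Si](C(C)C)(C(C)C)C(C)C)[C@@H]1C#CCOCc1ccc(OC)cc1 | intermediate
14 | series-A alkenylstannane: C7H=C8(SnBu3)–C9H2OPMB, C9 cis to C6 | CC(C)[C@H]1CC[C@@]2(COC(C)(C)O2)[C@@H](CO[Si](C(C)C)(C(C)C)C(C)C)[C@@H]1/C=C(/[Sn](CCCC)(CCCC)CCCC)COCc1ccc(OC)cc1 | intermediate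
15 | series-A alkenyl iodide: C7H=C8(I)–C9H2OPMB, C9 cis to C6 | CC(C)[C@H]1CC[C@@]2(COC(C)(C)O2)[C@@H](CO[Si](C(C)C)(C(C)C)C(C)C)[C@@H]1/C=C(/I)COCc1ccc(OC)cc1 | intermediate
16 | series-A primary alcohol (C11–OH) | CC(C)[C@H]1CC[C@@]2(COC(C)(C)O2)[C@@H](CO)[C@@H]1/C=C(/I)COCc1ccc(OC)cc1 | intermediate
17 | series-A C11 carboxylic acid | CC(C)[C@H]1CC[C@@]2(COC(C)(C)O2)[C@@H](C(=O)O)[C@@H]1/C=C(/I)COCc1ccc(OC)cc1 | intermediate
18 | series-A hydroxy acid (C9–OH, C11 acid) | CC(C)[C@H]1CC[C@@]2(COC(C)(C)O2)[C@@H](C(=O)O)[C@@H]1/C=C(/I)CO | intermediate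
19 | series-A iodo-oxepinone acetonide (C8 iodide; rings A and B trans-fused) | CC(C)[C@H]1CC[C@@]3(COC(C)(C)O3)[C@H]2C(=O)OCC(I)=C[C@H]12 | intermediate
20 | (R)-trimethyl{[4-(propan-2-yl)cyclohex-1-en-1-yl]oxy}silane | CC(C)[C@@H]1CCC(O[Si](C)(C)C)=CC1 | intermediate
21 | (S)-cryptone, (S)-4-(propan-2-yl)cyclohex-2-en-1-one | CC(C)[C@@H]1CCC(=O)C=C1 | intermediate
22 | series-B silyl enol ether (enantiomer of 8) | CC(C)[C@@H]1CCC(O[Si](C)(C)C)=C[C@H]1C#CCOCc1ccc(OC)cc1 | intermediate
23 | series-B lithium enolate (enantiomer of 9) | CC(C)[C@@H]1CCC(O[Li])=C[C@H]1C#CCOCc1ccc(OC)cc1 | intermediate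
24 | series-B ketone (enantiomer of 10) | CC(C)[C@@H]1CCC(=O)[C@H](CO[Si](C(C)C)(C(C)C)C(C)C)[C@H]1C#CCOCc1ccc(OC)cc1 | intermediate
25 | series-B spiro-epoxide (enantiomer of 11) | CC(C)[C@@H]1CC[C@]2(CO2)[C@H](CO[Si](C(C)C)(C(C)C)C(C)C)[C@H]1C#CCOCc1ccc(OC)cc1 | intermediate
26 | series-B diol (enantiomer of 12) | CC(C)[C@@H]1CC[C@](O)(CO)[C@H](CO[Si](C(C)C)(C(C)C)C(C)C)[C@H]1C#CCOCc1ccc(OC)cc1 | intermediate
27 | series-B acetonide (enantiomer of 13) | CC(C)[C@@H]1CC[C@]2(COC(C)(C)O2)[C@H](CO[Si](C(C)C)(C(C)C)C(C)C)[C@H]1C#CCOCc1ccc(OC)cc1 | intermediate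
28 | series-B alkenylstannane (enantiomer of 14) | CC(C)[C@@H]1CC[C@]2(COC(C)(C)O2)[C@H](CO[Si](C(C)C)(C(C)C)C(C)C)[C@H]1/C=C(/[Sn](CCCC)(CCCC)CCCC)COCc1ccc(OC)cc1 | intermediate
29 | series-B alkenyl iodide (enantiomer of 15) | CC(C)[C@@H]1CC[C@]2(COC(C)(C)O2)[C@H](CO[Si](C(C)C)(C(C)C)C(C)C)[C@H]1/C=C(/I)COCc1ccc(OC)cc1 | intermediate
30 | series-B primary alcohol (enantiomer of 16) | CC(C)[C@@H]1CC[C@]2(COC(C)(C)O2)[C@H](CO)[C@H]1/C=C(/I)COCc1ccc(OC)cc1 | intermediate
31 | series-B C11 carboxylic acid (enantiomer of 17) | CC(C)[C@@H]1CC[C@]2(COC(C)(C)O2)[C@H](C(=O)O)[C@H]1/C=C(/I)COCc1ccc(OC)cc1 | intermediate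
32 | series-B hydroxy acid (enantiomer of 18) | CC(C)[C@@H]1CC[C@]2(COC(C)(C)O2)[C@H](C(=O)O)[C@H]1/C=C(/I)CO | intermediate
33 | series-B iodo-oxepinone acetonide (enantiomer of 19) | CC(C)[C@@H]1CC[C@]3(COC(C)(C)O3)[C@@H]2C(=O)OCC(I)=C[C@@H]12 | intermediate
34 | carbon monoxide | [C-]#[O+] | starting material
35 | series-B PMB ester acetonide (C12 PMB ester on C8) | CC(C)[C@@H]1CC[C@]3(COC(C)(C)O3)[C@@H]2C(=O)OCC(C(=O)OCc4ccc(OC)cc4)=C[C@@H]12 | intermediate
36 | series-B diol PMB ester (C4–OH and C13–OH free; alcohol partner) | OC[C@@]1(O)CC[C@@H](C(C)C)[C@@H]2C=C(C(=O)OCc3ccc(OC)cc3)COC(=O)[C@H]21 | intermediate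
37 | protected dimer (acetonide on the acyl half, PMB ester on the alcohol half; C12 of series A esterified by O–C13 of series B) | CC(C)[C@H]1CC[C@@]5(COC(C)(C)O5)[C@H]2C(=O)OCC(C(=O)OC[C@@]3(O)CC[C@@H](C(C)C)[C@@H]4C=C(C(=O)OCc6ccc(OC)cc6)COC(=O)[C@H]43)=C[C@H]12 | intermediate
38 | CNP0340505.1 | CC(C)[C@H]1CC[C@@](O)(CO)[C@H]2C(=O)OCC(C(=O)OC[C@@]3(O)CC[C@@H](C(C)C)[C@@H]4C=C(C(=O)O)COC(=O)[C@H]43)=C[C@H]12 | target

**Count and risks**

Total step count: 30. Longest linear sequence: 16 steps (steps 15–30, from 5 through series B to 38).

Steps most likely to fail: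

1. Step 29. Capture of the acylpalladium by the neopentyl-type primary hydroxyl may be too slow, so that hydrolysis by traces of water, palladium-mediated ionisation of an allylic C9–O10 lactone bond, or migration of the lactone acyl group onto the free C13 hydroxyl of 36 takes over. Fallback: the carbon–carbon and the ester bond are made separately. Starting from 19, carbonylation with water as a fast, abundant nucleophile (Pd(OAc)2, Xantphos, CO, H2O, Et3N, THF, 50 °C) gives the series-A acetonide-protected C12 carboxylic acid F1. This is joined to 36 at the primary hydroxyl by carbodiimide esterification (EDC·HCl, DMAP, CH2Cl2, 0 °C), which returns to the route at 37.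

2. Step 7 (and its mirror image, step 19). The ylide may add with poor axial preference, or act as a base and expel the β-silyloxy group by E1cB elimination. Fallback: olefination and dihydroxylation replace the epoxide route. Starting from 10, non-basic Lombardo–Takai methylenation (CH2Br2, Zn, TiCl4, THF/CH2Cl2) gives the series-A 4-methylidene compound F2. Catalytic dihydroxylation (OsO4 cat., N-methylmorpholine N-oxide, acetone/H2O), in which the bulky oxidant is expected to approach from the equatorial side, then gives the diol and returns to the route at 12, by-passing 11. In series B the same detour runs from 24 through the series-B 4-methylidene compound F3 to 26.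

3. Step 6 (and its mirror image, step 18). The enolate may be alkylated on oxygen, or exchange protons and lose its regiochemistry before the carbon–carbon bond forms. Fallback: a Lewis-acid aldol replaces the alkylation. Starting from 8, a Mukaiyama aldol reaction with aqueous formaldehyde (Yb(OTf)3 cat., THF/H2O, rt) gives the series-A β-hydroxy ketone F4, which is silylated (iPr3SiOTf, 2,6-lutidine, CH2Cl2, −78 °C) and returns to the route at 10. In series B the same detour runs from 22 through the series-B β-hydroxy ketone F5 to 24.

**Further compounds**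

F1 | step 29 | series-A acetonide-protected C12 carboxylic acid (CO2H on C8 in place of I in 19) | CC(C)[C@H]1CC[C@@]3(COC(C)(C)O3)[C@H]2C(=O)OCC(C(=O)O)=C[C@H]12
F2 | step 7 | series-A 4-methylidene compound (C4=CH2 in place of C4=O in 10) | CC(C)[C@H]1CCC(=C)[C@@H](CO[Si](C(C)C)(C(C)C)C(C)C)[C@@H]1C#CCOCc1ccc(OC)cc1
F3 | step 19 | series-B 4-methylidene compound (enantiomer of F2) | CC(C)[C@@H]1CCC(=C)[C@H](CO[Si](C(C)C)(C(C)C)C(C)C)[C@H]1C#CCOCc1ccc(OC)cc1
F4 | step 6 | series-A β-hydroxy ketone (C11–OH free in place of OTIPS in 10) | CC(C)[C@H]1CCC(=O)[C@@H](CO)[C@@H]1C#CCOCc1ccc(OC)cc1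
F5 | step 18 | series-B β-hydroxy ketone (enantiomer of F4) | CC(C)[C@@H]1CCC(=O)[C@H](CO)[C@H]1C#CCOCc1ccc(OC)cc1
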